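**Plan**

1. Retrosynthesis (drimane numbering, see remark): the acyl groups and the side-chain isopropylidene (cross-metathesis) go first. Then C-4–C-5 and C-9–C-10 are cut in one stroke, C-8=CH2 being traced to a CH2SiMe3 group and the C-3(Br)/C-4 pair to a bromohydrin, which opens the bicycle to an acyclic (2Z,6E)-dienyl allylsilane. Then C-9–CH2Ar and C-8–CH2Si (one alkyne carbometallation), the side-chain bond next to C-4, and C-6–C-7.
2. Forward: geranyl bromide + silylpropyne → terminal allylic oxidation → Sharpless epoxidation → allylation → three-component union with the benzylic bromide → bromohydrin. Ring A (C-1 to C-5, C-10) and then, last, the methylidene ring B (C-5 to C-10) form in one operation; cross-metathesis and saponification finish.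
3. Enabling feature: an equatorial secondary bromide at C-3 beside quaternary C-4, a trans fusion at C-5/C-10 and an exocyclic methylene at C-8 next to an equatorial C-9 substituent are the imprint of an anti-opened bromonium ion relayed through a 1,5-diene to an allylsilane in a chair–chair array.
4. Stereochemistry: C-3 and C-4 come from one Sharpless epoxidation (L-(+)-tartrate), carried on by SN2 bromide opening and double inversion at C-4. C-5, C-10 and C-9 are set by substrate control in the key step from the E alkene of geranyl bromide and the Z allylsilane from syn-carbocupration.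

Key step: step 11

Remark: C-1 to C-10 are the decalin carbons in drimane numbering (Br on C-3, methyl and side chain on C-4, methylidene on C-8, arylmethyl on C-9, angular methyl on C-10).
Assumption: the epoxidation of 5 follows the usual facial rule for E allylic alcohols (L-(+)-tartrate gives the 2S,3S epoxy alcohol, as with geraniol).

**Route**

Step 1
Reactants: 1 geranyl bromide [(2E)-1-bromo-3,7-dimethylocta-2,6-diene]; 2 1-(trimethylsilyl)propyne
Product: 4 trimethyl[(5E)-6,10-dimethylundeca-5,9-dien-1-yn-1-yl]silane, via 3-lithio-1-(trimethylsilyl)propyne 3 (not isolated)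
Conditions: 2, n-BuLi, THF, −78 °C; then 1, −78 → 0 °C
Reagents that add atoms: none
Why: the silyl-capped propargylic lithium reagent alkylates the primary allylic bromide by SN2 at its CH2 end (the silyl group suppresses allenyl attack), leaving the E alkene untouched.

Step 2
Reactants: 4
Product: 5 (2E,6E)-2,6-dimethyl-11-(trimethylsilyl)undeca-2,6-dien-10-yn-1-ol
Conditions: SeO2 (cat.), t-BuOOH, salicylic acid (cat.), CH2Cl2, 0 °C → rt, stopped at partial conversion
Reagents that add atoms: selenium dioxide O=[Se]=O (catalytic oxygen carrier); tert-butyl hydroperoxide CC(C)(C)OO (stoichiometric oxygen source)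
Why: Riley allylic oxidation (ene reaction, then [2,3]-shift) should attack the more accessible terminal isopropylidene at its E methyl, giving the E primary allylic alcohol that later directs the epoxidation.

Step 3
Reactants: 5
Product: 6 [(2S,3S)-2-methyl-3-[(3E)-3-methyl-8-(trimethylsilyl)oct-3-en-7-yn-1-yl]oxiran-2-yl]methanol
Conditions: Ti(OiPr)4 (10 mol%), L-(+)-diethyl tartrate (12 mol%), t-BuOOH, 4 Å MS, CH2Cl2, −20 °C
Reagents that add atoms: tert-butyl hydroperoxide CC(C)(C)OO
Why: Sharpless asymmetric epoxidation touches only the alkene with the allylic hydroxyl; L-(+)-tartrate sets both epoxide carbons (2S,3S) and the E geometry fixes their relative configuration.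

Step 4
Reactants: 6
Product: 8 (2S,3S)-2-(but-3-en-1-yl)-2-methyl-3-[(3E)-3-methyl-8-(trimethylsilyl)oct-3-en-7-yn-1-yl]oxirane, via epoxy triflate 7 (not isolated)
Conditions: Tf2O, 2,6-lutidine, CH2Cl2, −78 °C; cold filtration through a short silica pad; then allylMgBr, CuBr·SMe2 (10 mol%), Et2O, −78 → −20 °C
Reagents that add atoms: allylmagnesium bromide C=CC[Mg]Br
Why: copper-catalysed Grignard coupling with a primary alkyl triflate (SN2 at carbon) should outrun attack on the trisubstituted epoxide, and no stereocentre is touched; the side chain is held as a monosubstituted alkene until after the key step.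

Step 5
Reactants: 8
Product: 9 (2S,3S)-2-(but-3-en-1-yl)-2-methyl-3-[(3E)-3-methyloct-3-en-7-yn-1-yl]oxirane
Conditions: K2CO3 (cat.), MeOH, rt
Reagents that add atoms: none
Why: base-catalysed methanolysis of the alkynyl C–Si bond; epoxide and alkenes are inert to these conditions.

Step 6
Reactants: 10 methyl 4-hydroxy-3-methylbenzoate
Product: 11 methyl 3-bromo-4-hydroxy-5-methylbenzoate
Conditions: NBS, MeCN, 0 °C → rt
Reagents that add atoms: N-bromosuccinimide O=C1CCC(=O)N1Br
Why: electrophilic aromatic bromination at the only free position ortho to the phenol (para is blocked by the ester).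

Step 7
Reactants: 11
Product: 12 methyl 3-bromo-4-[(2,2-dimethylpropanoyl)oxy]-5-methylbenzoate
Conditions: PivCl, Et3N, DMAP (cat.), CH2Cl2, rt
Reagents that add atoms: pivaloyl chloride CC(C)(C)C(=O)Cl
Why: O-acylation; the pivalate should survive radical bromination, the organocopper step and the cationic cyclisation, keeps the phenol from trapping cations, and is removed by hydroxide at the end.

Step 8
Reactants: 12
Product: 13 methyl 3-bromo-5-(bromomethyl)-4-[(2,2-dimethylpropanoyl)oxy]benzoate
Conditions: NBS, AIBN (cat.), PhCF3, 85 °C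
Reagents that add atoms: N-bromosuccinimide O=C1CCC(=O)N1Br
Why: Wohl–Ziegler bromination of the only benzylic methyl group.

Step 9
Reactants: 9; 13
Product: 15 methyl 3-bromo-5-[(2Z,6E)-9-[(2S,3S)-3-(but-3-en-1-yl)-3-methyloxiran-2-yl]-7-methyl-3-[(trimethylsilyl)methyl]nona-2,6-dien-1-yl]-4-[(2,2-dimethylpropanoyl)oxy]benzoate, via alkenylcopper 14 (not isolated)
Conditions: Me3SiCH2MgCl, CuBr·SMe2, Et2O/Me2S, −40 °C; 9, −25 → 0 °C; then 13, DMPU, −20 °C → rt
Reagents that add atoms: (trimethylsilyl)methylmagnesium chloride C[Si](C)(C)C[Mg]Cl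
Why: syn-carbocupration of the terminal alkyne places CH2SiMe3 on the internal carbon and copper on the terminal one, and alkylation of the alkenylcopper by the benzylic bromide with retention leaves arylmethyl and silylmethyl cis (2Z) in one three-component operation.

Step 10
Reactants: 15
Product: 16 methyl 3-bromo-5-[(2Z,6E,10R,11S)-10-bromo-11-hydroxy-7,11-dimethyl-3-[(trimethylsilyl)methyl]pentadeca-2,6,14-trien-1-yl]-4-[(2,2-dimethylpropanoyl)oxy]benzoate
Conditions: Li2NiBr4 (from LiBr and NiBr2), THF, 0 °C → rt; pH 7 aqueous work-up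
Reagents that add atoms: dilithium tetrabromonickelate [Li+].[Li+].[Ni+2].[Br-].[Br-].[Br-].[Br-]
Why: soft bromide should open the trisubstituted epoxide by SN2 at the less substituted carbon, giving the anti bromohydrin with inversion at the C–Br carbon (10R) and retention at the tertiary carbinol (11S).

Step 11
Reactants: 16
Product: 18 methyl 3-bromo-5-{[(1R,4aS,5R,6R,8aS)-6-bromo-5-(but-3-en-1-yl)-5,8a-dimethyl-2-methylidenedecahydronaphthalen-1-yl]methyl}-4-[(2,2-dimethylpropanoyl)oxy]benzoate, via tertiary triflate 17 (not isolated)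
Conditions: Tf2O, 2,6-di-tert-butyl-4-methylpyridine, CH2Cl2 (0.005 M), −78 → −40 °C; Et3N, then aq. NaHCO3
Reagents that add atoms: none
Why: Proposed new method: triflation of the tertiary alcohol gives 17, whose C–O bond should ionise with backside participation of the neighbouring bromine, so that one enantiomer of one bromonium ion forms at the only place where it can; the 6E alkene opens it anti at the tertiary carbon, and the new tertiary cation is trapped by the 2Z allylsilane, which loses Me3Si+ to leave the exocyclic methylene. The closest known reaction types are the enantiospecific generation of a bromonium ion from a scalemic bromohydrin derivative with capture by an internal alkene, bromonium-initiated polyene cyclisation with achiral Br+ donors, and the allylsilane-terminated epoxy-polyene cyclisation; new is their combination with in-situ tertiary-triflate activation. Ring closure: the bromine-bearing ring (C-1 to C-5, C-10) closes first by 6-endo attack of C-5 on C-4, then the methylidene ring (C-5 to C-10) closes last by 6-endo attack of C-9 on C-10, both through chairs. Stereocentres: C-3 is carried from 16 and ends equatorial because C–Br must be antiperiplanar to the forming C-4–C-5 bond; C-4 is formed with net retention (two inversions); the trans fusion C-5/C-10 follows from anti addition across the E alkene in the chair–chair array, and C-9 (equatorial arylmethyl, cis to the C-10 methyl) from the Z geometry of the allylsilane. Selectivity needed: site and absolute sense of bromonium formation (secured by the pre-installed bromohydrin, so no free Br+ meets the other alkenes; high dilution, low temperature and the non-nucleophilic monosubstituted side-chain alkene disfavour Br+ transfer), regiochemistry of termination (β-silicon effect gives only the exocyclic alkene) and freedom from protodesilylation (the hindered pyridine removes TfOH).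

Step 12
Reactants: 18
Product: 19 methyl 3-bromo-5-{[(1R,4aS,5R,6R,8aS)-6-bromo-5,8a-dimethyl-2-methylidene-5-(4-methylpent-3-en-1-yl)decahydronaphthalen-1-yl]methyl}-4-[(2,2-dimethylpropanoyl)oxy]benzoate
Conditions: Grubbs second-generation catalyst (5 mol%), 1,4-benzoquinone (10 mol%), 2-methyl-2-butene/CH2Cl2 (1:1), rt → 35 °C
Reagents that add atoms: 2-methyl-2-butene CC=C(C)C
Why: olefin cross-metathesis should convert the monosubstituted terminal alkene into the isopropylidene, while the hindered 1,1-disubstituted exocyclic methylene should not engage; benzoquinone suppresses Ru–H alkene migration.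

Step 13
Reactants: 19
Product: 20 callophycoic acid H, 3-bromo-5-{[(1R,4aS,5R,6R,8aS)-6-bromo-5,8a-dimethyl-2-methylidene-5-(4-methylpent-3-en-1-yl)decahydronaphthalen-1-yl]methyl}-4-hydroxybenzoic acid
Conditions: LiOH·H2O, THF/MeOH/H2O, 50 °C; then 1 M HCl to pH 3, 0 °C
Reagents that add atoms: lithium hydroxide [Li+].[OH-]
Why: saponification of the aryl pivalate and the methyl ester; the equatorial neopentyl-type secondary bromide cannot undergo SN2 or anti-E2, and the cold, mildly acidic work-up avoids phenol addition to the exocyclic alkene.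

**Compound list**

1 | geranyl bromide | CC(C)=CCC/C(C)=C/CBr | starting material
2 | 1-(trimethylsilyl)propyne | CC#C[Si](C)(C)C | starting material
3 | 3-lithio-1-(trimethylsilyl)propyne | [Li]CC#C[Si](C)(C)C | intermediate (not isolated)
4 | trimethyl[(5E)-6,10-dimethylundeca-5,9-dien-1-yn-1-yl]silane | C[Si](C)(C)C#CCC/C=C(\C)CCC=C(C)C | intermediate
5 | (2E,6E)-2,6-dimethyl-11-(trimethylsilyl)undeca-2,6-dien-10-yn-1-ol | C[Si](C)(C)C#CCC/C=C(\C)CC/C=C(\C)CO | intermediate
6 | [(2S,3S)-2-methyl-3-[(3E)-3-methyl-8-(trimethylsilyl)oct-3-en-7-yn-1-yl]oxiran-2-yl]methanol | C[Si](C)(C)C#CCC/C=C(\C)CC[C@@H]1O[C@@]1(C)CO | intermediate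
7 | triflate of 6 | C[Si](C)(C)C#CCC/C=C(\C)CC[C@@H]1O[C@@]1(C)COS(=O)(=O)C(F)(F)F | intermediate (not isolated)
8 | (2S,3S)-2-(but-3-en-1-yl)-2-methyl-3-[(3E)-3-methyl-8-(trimethylsilyl)oct-3-en-7-yn-1-yl]oxirane | C[Si](C)(C)C#CCC/C=C(\C)CC[C@@H]1O[C@@]1(C)CCC=C | intermediate
9 | (2S,3S)-2-(but-3-en-1-yl)-2-methyl-3-[(3E)-3-methyloct-3-en-7-yn-1-yl]oxirane | C#CCC/C=C(\C)CC[C@@H]1O[C@@]1(C)CCC=C | intermediate
10 | methyl 4-hydroxy-3-methylbenzoate | COC(=O)c1ccc(O)c(C)c1 | starting material
11 | methyl 3-bromo-4-hydroxy-5-methylbenzoate | COC(=O)c1cc(C)c(O)c(Br)c1 | intermediate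
12 | methyl 3-bromo-4-[(2,2-dimethylpropanoyl)oxy]-5-methylbenzoate | COC(=O)c1cc(C)c(OC(=O)C(C)(C)C)c(Br)c1 | intermediate
13 | methyl 3-bromo-5-(bromomethyl)-4-[(2,2-dimethylpropanoyl)oxy]benzoate | COC(=O)c1cc(CBr)c(OC(=O)C(C)(C)C)c(Br)c1 | intermediate
14 | [(1Z,5E)-8-[(2S,3S)-3-(but-3-en-1-yl)-3-methyloxiran-2-yl]-6-methyl-2-[(trimethylsilyl)methyl]octa-1,5-dien-1-yl]copper | [Cu]/C=C(\C[Si](C)(C)C)CC/C=C(\C)CC[C@@H]1O[C@@]1(C)CCC=C | intermediate (not isolated)
15 | methyl 3-bromo-5-[(2Z,6E)-9-[(2S,3S)-3-(but-3-en-1-yl)-3-methyloxiran-2-yl]-7-methyl-3-[(trimethylsilyl)methyl]nona-2,6-dien-1-yl]-4-[(2,2-dimethylpropanoyl)oxy]benzoate | COC(=O)c1cc(Br)c(OC(=O)C(C)(C)C)c(C/C=C(\C[Si](C)(C)C)CC/C=C(\C)CC[C@@H]2O[C@@]2(C)CCC=C)c1 | intermediate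
16 | methyl 3-bromo-5-[(2Z,6E,10R,11S)-10-bromo-11-hydroxy-7,11-dimethyl-3-[(trimethylsilyl)methyl]pentadeca-2,6,14-trien-1-yl]-4-[(2,2-dimethylpropanoyl)oxy]benzoate | COC(=O)c1cc(Br)c(OC(=O)C(C)(C)C)c(C/C=C(\C[Si](C)(C)C)CC/C=C(\C)CC[C@@H](Br)[C@@](C)(O)CCC=C)c1 | intermediate
17 | 11-O-triflate of 16 | COC(=O)c1cc(Br)c(OC(=O)C(C)(C)C)c(C/C=C(\C[Si](C)(C)C)CC/C=C(\C)CC[C@@H](Br)[C@@](C)(OS(=O)(=O)C(F)(F)F)CCC=C)c1 | intermediate (not isolated)
18 | methyl 3-bromo-5-{[(1R,4aS,5R,6R,8aS)-6-bromo-5-(but-3-en-1-yl)-5,8a-dimethyl-2-methylidenedecahydronaphthalen-1-yl]methyl}-4-[(2,2-dimethylpropanoyl)oxy]benzoate | C=C1CC[C@@H]2[C@@](C)(CCC=C)[C@H](Br)CC[C@@]2(C)[C@@H]1Cc1cc(C(=O)OC)cc(Br)c1OC(=O)C(C)(C)C | intermediate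
19 | methyl 3-bromo-5-{[(1R,4aS,5R,6R,8aS)-6-bromo-5,8a-dimethyl-2-methylidene-5-(4-methylpent-3-en-1-yl)decahydronaphthalen-1-yl]methyl}-4-[(2,2-dimethylpropanoyl)oxy]benzoate | C=C1CC[C@@H]2[C@@](C)(CCC=C(C)C)[C@H](Br)CC[C@@]2(C)[C@@H]1Cc1cc(C(=O)OC)cc(Br)c1OC(=O)C(C)(C)C | intermediate
20 | callophycoic acid H | C=C1CC[C@@H]2[C@@](C)(CCC=C(C)C)[C@H](Br)CC[C@@]2(C)[C@@H]1Cc1cc(C(=O)O)cc(Br)c1O | target

**Totals**

Total step count: 13. Longest linear sequence: 10 (steps 1–5 and 9–13, from geranyl bromide).

**Steps most likely to fail**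

1. Step 11 (Proposed new method). What may go wrong: ionisation without full bromine bridging (open cation, hence loss of configuration at C-4 or E1 loss of a proton), Br+ transfer to another alkene before ring closure (erosion of enantiopurity and of site control), or protodesilylation of the allylsilane before the second ring closes. The fallback uses known chemistry only; it sets out from 5 and returns at 18. Sharpless epoxidation of 5 with D-(−)-diethyl tartrate should give the enantiomeric (2R,3R)-epoxy alcohol F1. The operations of steps 4, 5 and 9 then lead through the epoxy triflate F2 to the butenyl epoxide F3, the terminal alkyne F4, the alkenylcopper F5 and the (2R,3R)-epoxy allylsilane F6. A Lewis-acid epoxy-polyene cyclisation (MeAlCl2, CH2Cl2, −78 °C), terminated by the allylsilane, opens the epoxide with a single inversion at C-4 and should give the equatorial C-3 alcohol F7 in the correct absolute series. Dess–Martin oxidation gives the C-3 ketone F8, L-Selectride (THF, −78 °C) delivers hydride from the equatorial side to give the axial alcohol F9, and Appel bromination (CBr4, PPh3) with inversion gives 18.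

2. Step 9. What may go wrong: slow alkylation of the alkenylcopper by the hindered, doubly ortho-substituted benzylic bromide, with homocoupling or acyl transfer competing, and opening of the epoxide by the magnesium salts during the long carbocupration. The fallback sets out from 9 and 13 and returns at 15. The carbocupration is run as before and 14 is quenched with iodine to give the (Z)-alkenyl iodide F10. Separately, 13 is converted with zinc dust/LiCl (THF, rt) into the benzylic zinc bromide F11. A Pd-catalysed Negishi coupling (Pd(OAc)2/SPhos, THF, rt), in which the alkenyl iodide reacts ahead of the aryl bromide, joins them to 15.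

3. Step 10. What may go wrong: bromide attack at the tertiary instead of the hindered secondary epoxide carbon, or Lewis-acid rearrangement of the epoxide to a carbonyl compound. The fallback sets out from 15 and returns at 18. The epoxide is opened on purpose at the tertiary carbon (MgBr2·OEt2, Et2O, −20 °C, inversion there) to give the regioisomeric anti bromohydrin F12. Under the conditions of step 11 its secondary triflate F13 should ionise with participation of the tertiary bromine to the same bromonium ion and so give 18.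

**Further compounds**

F1 | step 11 | [(2R,3R)-2-methyl-3-[(3E)-3-methyl-8-(trimethylsilyl)oct-3-en-7-yn-1-yl]oxiran-2-yl]methanol | C[Si](C)(C)C#CCC/C=C(\C)CC[C@H]1O[C@]1(C)CO
F2 | step 11 | triflate of F1 | C[Si](C)(C)C#CCC/C=C(\C)CC[C@H]1O[C@]1(C)COS(=O)(=O)C(F)(F)F
F3 | step 11 | (2R,3R)-2-(but-3-en-1-yl)-2-methyl-3-[(3E)-3-methyl-8-(trimethylsilyl)oct-3-en-7-yn-1-yl]oxirane | C[Si](C)(C)C#CCC/C=C(\C)CC[C@H]1O[C@]1(C)CCC=C
F4 | step 11 | (2R,3R)-2-(but-3-en-1-yl)-2-methyl-3-[(3E)-3-methyloct-3-en-7-yn-1-yl]oxirane | C#CCC/C=C(\C)CC[C@H]1O[C@]1(C)CCC=C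
F5 | step 11 | [(1Z,5E)-8-[(2R,3R)-3-(but-3-en-1-yl)-3-methyloxiran-2-yl]-6-methyl-2-[(trimethylsilyl)methyl]octa-1,5-dien-1-yl]copper | [Cu]/C=C(\C[Si](C)(C)C)CC/C=C(\C)CC[C@H]1O[C@]1(C)CCC=C
F6 | step 11 | methyl 3-bromo-5-[(2Z,6E)-9-[(2R,3R)-3-(but-3-en-1-yl)-3-methyloxiran-2-yl]-7-methyl-3-[(trimethylsilyl)methyl]nona-2,6-dien-1-yl]-4-[(2,2-dimethylpropanoyl)oxy]benzoate | COC(=O)c1cc(Br)c(OC(=O)C(C)(C)C)c(C/C=C(\C[Si](C)(C)C)CC/C=C(\C)CC[C@H]2O[C@]2(C)CCC=C)c1
F7 | step 11 | methyl 3-bromo-5-{[(1R,4aS,5R,6R,8aS)-5-(but-3-en-1-yl)-6-hydroxy-5,8a-dimethyl-2-methylidenedecahydronaphthalen-1-yl]methyl}-4-[(2,2-dimethylpropanoyl)oxy]benzoate | C=C1CC[C@@H]2[C@@](C)(CCC=C)[C@H](O)CC[C@@]2(C)[C@@H]1Cc1cc(C(=O)OC)cc(Br)c1OC(=O)C(C)(C)C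
F8 | step 11 | methyl 3-bromo-5-{[(1R,4aS,5R,8aS)-5-(but-3-en-1-yl)-5,8a-dimethyl-2-methylidene-6-oxodecahydronaphthalen-1-yl]methyl}-4-[(2,2-dimethylpropanoyl)oxy]benzoate | C=C1CC[C@@H]2[C@@](C)(CCC=C)C(=O)CC[C@@]2(C)[C@@H]1Cc1cc(C(=O)OC)cc(Br)c1OC(=O)C(C)(C)C
F9 | step 11 | methyl 3-bromo-5-{[(1R,4aS,5R,6S,8aS)-5-(but-3-en-1-yl)-6-hydroxy-5,8a-dimethyl-2-methylidenedecahydronaphthalen-1-yl]methyl}-4-[(2,2-dimethylpropanoyl)oxy]benzoate | C=C1CC[C@@H]2[C@@](C)(CCC=C)[C@@H](O)CC[C@@]2(C)[C@@H]1Cc1cc(C(=O)OC)cc(Br)c1OC(=O)C(C)(C)C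
F10 | step 9 | (2S,3S)-2-(but-3-en-1-yl)-3-[(3E,7Z)-8-iodo-3-methyl-7-[(trimethylsilyl)methyl]octa-3,7-dien-1-yl]-2-methyloxirane | I/C=C(\C[Si](C)(C)C)CC/C=C(\C)CC[C@@H]1O[C@@]1(C)CCC=C
F11 | step 9 | {[3-bromo-2-[(2,2-dimethylpropanoyl)oxy]-5-(methoxycarbonyl)phenyl]methyl}zinc bromide | COC(=O)c1cc(C[Zn]Br)c(OC(=O)C(C)(C)C)c(Br)c1
F12 | step 10 | methyl 3-bromo-5-[(2Z,6E,10S,11R)-11-bromo-10-hydroxy-7,11-dimethyl-3-[(trimethylsilyl)methyl]pentadeca-2,6,14-trien-1-yl]-4-[(2,2-dimethylpropanoyl)oxy]benzoate | COC(=O)c1cc(Br)c(OC(=O)C(C)(C)C)c(C/C=C(\C[Si](C)(C)C)CC/C=C(\C)CC[C@H](O)[C@](C)(Br)CCC=C)c1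
F13 | step 10 | 10-O-triflate of F12 | COC(=O)c1cc(Br)c(OC(=O)C(C)(C)C)c(C/C=C(\C[Si](C)(C)C)CC/C=C(\C)CC[C@H](OS(=O)(=O)C(F)(F)F)[C@](C)(Br)CCC=C)c1
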